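## Retrosynthetic overview

1. Numbering (p-menthane): C1 = C(CH3)(OH), C2 = CH bearing the trione, C3 = CH2, C4 = CH bearing isopropenyl, C5 and C6 = CH2. Last bonds cut: C1–CH3 (methyl carbanion onto a C1 ketone) and C2–C(trione) (C-alkylation of the trione enolate by a C2 bromide).
2. What remains is 4-isopropenylcyclohexanone, which has a mirror plane as the free ketone. It is therefore carried as a regio-defined silyl enol ether (C1=C2), with the isopropenyl group carried as an acetyl group.
3. Key disconnection: the cyclohexane ring by [4+2] of a 2-siloxybuta-1,3-diene (C6=C1–C2=C3) with methyl vinyl ketone (C4=C5), forming C5–C6 and C3–C4. The enabling feature: the O-bearing C1 and C4 (whose side-chain carbon can be written as C=O) stand 1,4 on the six-membered carbocycle, and C5 and C6 are plain CH2 groups.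
4. Stereo relay: C4 from the chiral catalyst of the cycloaddition; C2 by epimerisation α to the C1 ketone (cis-2,4-diequatorial); C1 by equatorial delivery of methyl.
5. Ring order: the carbocycle is the only ring built (step 2). The trione ring comes from an aromatic acylphloroglucinol by dearomative gem-diprenylation (step 5).

Key step: step 2

Assumption: the (R)-prolinol-derived oxazaborolidinium catalyst is taken to give (S)-3 with the acyclic enone; if the sense is the opposite, the mirror-image catalyst is used and nothing else changes.

## Route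

Step 1
Reactants: 1 methyl vinyl ketone (but-3-en-2-one)
Product: 2 2-(triisopropylsilyloxy)buta-1,3-diene
Conditions: iPr3SiOTf, Et3N, CH2Cl2, 0 °C → rt
Reagents that add atoms: triisopropylsilyl trifluoromethanesulfonate, CC(C)[Si](C(C)C)(C(C)C)OS(=O)(=O)C(F)(F)F
Why: Silyl enol ether formation by soft enolisation: the silyl triflate activates the carbonyl oxygen, triethylamine removes a proton from the methyl group and the cross-conjugated 2-siloxydiene results, the bulky triisopropylsilyl group being chosen so that the diene and the later enol ether withstand the acidic catalyst of step 2; no stereocentre is formed.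

Step 2
Reactants: 2 2-(triisopropylsilyloxy)buta-1,3-diene; 1 methyl vinyl ketone (1.5 equiv)
Product: 3 (S)-1-[4-(triisopropylsilyloxy)cyclohex-3-en-1-yl]ethan-1-one
Conditions: (R)-3,3-diphenyl-1-(2-methylphenyl)tetrahydro-1H,3H-pyrrolo[1,2-c][1,3,2]oxazaborole·HN(SO2CF3)2 (15 mol%), CH2Cl2, −78 °C
Reagents that add atoms: none
Why: The enone binds through its carbonyl oxygen to the cationic boron of the catalyst, which lowers its LUMO, and it then undergoes a concerted, asynchronous [4π+2π] cycloaddition with the diene, the C5–C6 bond (enone β-carbon to the diene CH2 next to the siloxy-bearing carbon, the terminus with the largest HOMO coefficient) being the more advanced one in the transition state. The closest known reaction type is the chiral oxazaborolidinium-catalysed Diels–Alder reaction of 2-(trialkylsiloxy)butadienes with acrylates, vinyl ketones and quinones. The cyclohexene ring is closed by intermolecular [4+2] cycloaddition, C5–C6 and C3–C4 being formed suprafacially on both components in one step. The only new stereocentre, C4, is controlled by the catalyst, whose aryl groups shield one face of the bound vinyl ketone so that the diene adds to the open face and (S)-C4 results. The selectivity needed is regiochemical (acetyl 1,4 to the siloxy group) and enantiofacial; the first is secured by the 2-siloxy donor of the diene and the polarised enone, the second by the catalyst, while endo/exo is of no consequence because a single stereocentre is formed. The enol-ether double bond that remains lies between C1 and C2 only, so the product is chiral although the corresponding ketone has a mirror plane, and C2 is marked for the later C–C bond.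

Step 3
Reactants: 3 (S)-1-[4-(triisopropylsilyloxy)cyclohex-3-en-1-yl]ethan-1-one
Product: 4 (S)-triisopropyl{[4-(prop-1-en-2-yl)cyclohex-1-en-1-yl]oxy}silane
Conditions: Ph3PCH3Br, KN(SiMe3)2, THF, −78 → 0 °C
Reagents that add atoms: methyltriphenylphosphonium bromide, C[P+](c1ccccc1)(c1ccccc1)c1ccccc1.[Br-]
Why: Wittig methylenation turns the acetyl group into the isopropenyl group under non-acidic conditions that leave the silyl enol ether alone, and at low temperature the ylide should add to the carbonyl group faster than it removes the tertiary C4–H, so that the C4 configuration is kept; no new stereocentre.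

Step 4
Reactants: 4 (S)-triisopropyl{[4-(prop-1-en-2-yl)cyclohex-1-en-1-yl]oxy}silane
Product: 5 (4S)-2-bromo-4-(prop-1-en-2-yl)cyclohexan-1-one (both C2 epimers)
Conditions: NBS, THF, −78 °C; used crude
Reagents that add atoms: N-bromosuccinimide, O=C1CCC(=O)N1Br
Why: α-Bromination of a ketone through its silyl enol ether: the electron-rich C1=C2 double bond takes up bromine from NBS at C2 far faster than the isopropenyl group reacts, so the C2/C6 choice written in step 2 is turned into a leaving group at C2 only; the configuration at C2 is left open because it is replaced and equilibrated in step 6.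

Step 5
Reactants: 6 phlorisobutyrophenone (2-methyl-1-(2,4,6-trihydroxyphenyl)propan-1-one); 7 prenyl bromide (1-bromo-3-methylbut-2-ene, 2.2 equiv)
Product: 9 3,5-dihydroxy-2-(2-methylpropanoyl)-6,6-bis(3-methylbut-2-en-1-yl)cyclohexa-2,4-dien-1-one, via monoprenyl phloroglucinol 8 (not isolated)
Conditions: NaOMe (2.2 equiv), MeOH, 0 °C → rt
Reagents that add atoms: none
Why: Dearomative C-alkylation of a phloroglucinol anion with an allylic bromide (the reaction type that gives lupulone-type triones): the first prenyl group enters a free ring carbon and the second should enter the same carbon, which is now the most electron-rich one, to give the gem-diprenyl trione, with the 3,5-diprenyl isomer and O-alkylated material as expected by-products to be removed by chromatography; no stereocentre.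

Step 6
Reactants: 5 (4S)-2-bromo-4-(prop-1-en-2-yl)cyclohexan-1-one; 9 3,5-dihydroxy-2-(2-methylpropanoyl)-6,6-bis(3-methylbut-2-en-1-yl)cyclohexa-2,4-dien-1-one
Product: 11 3,5-dihydroxy-2-(2-methylpropanoyl)-6,6-bis(3-methylbut-2-en-1-yl)-4-[(1R,5S)-2-oxo-5-(prop-1-en-2-yl)cyclohexyl]cyclohexa-2,4-dien-1-one, via trans epimer 10 (not isolated)
Conditions: 9 + KOH (1.0 equiv), MeOH–H2O, 0 °C, then 5, 0 °C → rt; then KOH (0.3 equiv), rt; work-up at pH 5–6
Reagents that add atoms: none
Why: C-Alkylation of a cyclic 1,3-dicarbonyl anion with an α-halo ketone (the first stage of a Feist–Benary furan synthesis, known for cyclohexane-1,3-diones and 2-halocyclohexanones) forms the C2–C(trione) bond by SN2 displacement of the activated bromide, and the C2 stereocentre, now α to the C1 ketone, is then set under thermodynamic control by base-mediated epimerisation to the cis-2,4-diequatorial ketone (2R).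

Step 7
Reactants: 11 3,5-dihydroxy-2-(2-methylpropanoyl)-6,6-bis(3-methylbut-2-en-1-yl)-4-[(1R,5S)-2-oxo-5-(prop-1-en-2-yl)cyclohexyl]cyclohexa-2,4-dien-1-one
Product: 12 3,5-dihydroxy-4-[(1R,2R,5S)-2-hydroxy-2-methyl-5-(prop-1-en-2-yl)cyclohexyl]-2-(2-methylpropanoyl)-6,6-bis(3-methylbut-2-en-1-yl)cyclohexa-2,4-dien-1-one (target)
Conditions: MeLi (5 equiv), CeCl3 (5 equiv), THF, −78 °C; then H2O
Reagents that add atoms: methyllithium, [Li]C
Why: 1,2-Addition of an organocerium reagent to a ketone: two equivalents deprotonate the enol OH groups, which turns the trione into an unreactive polyanion, and the weakly basic methylcerium species should then add to C1 from the equatorial side, next to the axial C2–H and away from the axial hydrogens on C3 and C5 (with chelation between the ketone and the neighbouring enolate oxygen pointing the same way), so that methyl ends equatorial and the hydroxyl group axial and cis to the equatorial trione substituent, which is (1R).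

## Compound list

1 | methyl vinyl ketone (but-3-en-2-one) | CC(=O)C=C | starting material
2 | 2-(triisopropylsilyloxy)buta-1,3-diene | C=CC(=C)O[Si](C(C)C)(C(C)C)C(C)C | intermediate
3 | (S)-1-[4-(triisopropylsilyloxy)cyclohex-3-en-1-yl]ethan-1-one | CC(=O)[C@H]1CCC(O[Si](C(C)C)(C(C)C)C(C)C)=CC1 | intermediate
4 | (S)-triisopropyl{[4-(prop-1-en-2-yl)cyclohex-1-en-1-yl]oxy}silane | C=C(C)[C@H]1CCC(O[Si](C(C)C)(C(C)C)C(C)C)=CC1 | intermediate
5 | (4S)-2-bromo-4-(prop-1-en-2-yl)cyclohexan-1-one (both C2 epimers) | C=C(C)[C@H]1CCC(=O)C(Br)C1 | intermediate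
6 | phlorisobutyrophenone (2-methyl-1-(2,4,6-trihydroxyphenyl)propan-1-one) | CC(C)C(=O)c1c(O)cc(O)cc1O | starting material
7 | prenyl bromide (1-bromo-3-methylbut-2-ene) | CC(C)=CCBr | starting material
8 | 2-methyl-1-[2,4,6-trihydroxy-3-(3-methylbut-2-en-1-yl)phenyl]propan-1-one | CC(C)C(=O)c1c(O)cc(O)c(CC=C(C)C)c1O | intermediate
9 | 3,5-dihydroxy-2-(2-methylpropanoyl)-6,6-bis(3-methylbut-2-en-1-yl)cyclohexa-2,4-dien-1-one | CC(C)C(=O)C1=C(O)C=C(O)C(CC=C(C)C)(CC=C(C)C)C1=O | intermediate
10 | 3,5-dihydroxy-2-(2-methylpropanoyl)-6,6-bis(3-methylbut-2-en-1-yl)-4-[(1S,5S)-2-oxo-5-(prop-1-en-2-yl)cyclohexyl]cyclohexa-2,4-dien-1-one (trans epimer) | C=C(C)[C@H]1CCC(=O)[C@H](C2=C(O)C(CC=C(C)C)(CC=C(C)C)C(=O)C(C(=O)C(C)C)=C2O)C1 | intermediate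
11 | 3,5-dihydroxy-2-(2-methylpropanoyl)-6,6-bis(3-methylbut-2-en-1-yl)-4-[(1R,5S)-2-oxo-5-(prop-1-en-2-yl)cyclohexyl]cyclohexa-2,4-dien-1-one | C=C(C)[C@H]1CCC(=O)[C@@H](C2=C(O)C(CC=C(C)C)(CC=C(C)C)C(=O)C(C(=O)C(C)C)=C2O)C1 | intermediate
12 | 3,5-dihydroxy-4-[(1R,2R,5S)-2-hydroxy-2-methyl-5-(prop-1-en-2-yl)cyclohexyl]-2-(2-methylpropanoyl)-6,6-bis(3-methylbut-2-en-1-yl)cyclohexa-2,4-dien-1-one | C=C(C)[C@H]1CC[C@@](C)(O)[C@@H](C2=C(O)C(CC=C(C)C)(CC=C(C)C)C(=O)C(C(=O)C(C)C)=C2O)C1 | target

## Step count and risks

Total step count: 7. Longest linear sequence: 6 steps (steps 1, 2, 3, 4, 6, 7); step 5 is the convergent branch.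

Steps most likely to fail:

Step 6. The ambident trione enolate may react at oxygen, or add to the ketone carbonyl first and then close a ring onto C2 (which would join the wrong carbon), or the bromo ketone may lose HBr. The fallback sets out from 5 and 9 and comes back at 11. Compound 5 is converted with NH2OH·HCl and NaOAc in MeOH into (4S)-2-bromo-4-(prop-1-en-2-yl)cyclohexan-1-one oxime F1. Na2CO3 in CH2Cl2 eliminates HBr to the transient (S)-1-nitroso-4-(prop-1-en-2-yl)cyclohex-1-ene F2, in which the carbonyl group is masked and only C2 is electrophilic. The enolate of 9 adds to it at C2 by conjugate addition, a known way to α-alkylate ketones with stabilised carbanions, and gives the oxime of 11 F3. Exchange of the oxime with aqueous glyoxylic acid, followed by a short equilibration with KOH in MeOH, returns 11.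

Step 7. The methyl group may be delivered with poor facial selectivity, or the hindered ketone may be enolised in place of being attacked. The fallback sets out from 11 and comes back at 12. Corey–Chaykovsky methylenation with dimethylsulfoxonium methylide (trimethylsulfoxonium iodide, NaH, DMSO) adds reversibly and places the new CH2 group equatorial, which should give the C1 spiro-epoxide of 11 with axial oxygen F4. LiBHEt3 in THF then opens the epoxide at its CH2 carbon and gives 12.

Step 2. The enantioselectivity may be insufficient with the acyclic enone, or the acid catalyst may cleave the silyl enol ether. The fallback sets out from 1 and 2 and comes back at 5. The cycloaddition is run without catalyst (toluene, 80 °C) and gives racemic 1-[4-(triisopropylsilyloxy)cyclohex-3-en-1-yl]ethan-1-one F5. Wittig methylenation gives racemic triisopropyl{[4-(prop-1-en-2-yl)cyclohex-1-en-1-yl]oxy}silane F6, and Bu4NF with AcOH gives the achiral ketone 4-(prop-1-en-2-yl)cyclohexan-1-one F7. Enantioselective deprotonation with lithium bis[(R)-1-phenylethyl]amide (or its mirror image, whichever removes the proton on the C2 side) with Me3SiCl present gives (S)-trimethyl{[4-(prop-1-en-2-yl)cyclohex-1-en-1-yl]oxy}silane F8. NBS in THF at −78 °C converts it into 5.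

## Further compounds

F1 | step 6 | (4S)-2-bromo-4-(prop-1-en-2-yl)cyclohexan-1-one oxime (C2 epimers, oxime geometry open) | C=C(C)[C@H]1CCC(=NO)C(Br)C1
F2 | step 6 | (S)-1-nitroso-4-(prop-1-en-2-yl)cyclohex-1-ene | C=C(C)[C@H]1CCC(N=O)=CC1
F3 | step 6 | oxime of 11 (C2 epimers): 3,5-dihydroxy-4-[(5S)-2-(hydroxyimino)-5-(prop-1-en-2-yl)cyclohexyl]-2-(2-methylpropanoyl)-6,6-bis(3-methylbut-2-en-1-yl)cyclohexa-2,4-dien-1-one | C=C(C)[C@H]1CCC(=NO)C(C2=C(O)C(CC=C(C)C)(CC=C(C)C)C(=O)C(C(=O)C(C)C)=C2O)C1
F4 | step 7 | spiro-epoxide of 11 at C1 (1-oxaspiro[2.5]octane; oxygen axial and cis to the trione substituent, CH2 in the place of the later methyl group) | C=C(C)[C@H]1CC[C@]2(CO2)[C@@H](C3=C(O)C(CC=C(C)C)(CC=C(C)C)C(=O)C(C(=O)C(C)C)=C3O)C1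
F5 | step 2 | racemic 1-[4-(triisopropylsilyloxy)cyclohex-3-en-1-yl]ethan-1-one | CC(=O)C1CCC(O[Si](C(C)C)(C(C)C)C(C)C)=CC1
F6 | step 2 | racemic triisopropyl{[4-(prop-1-en-2-yl)cyclohex-1-en-1-yl]oxy}silane | C=C(C)C1CCC(O[Si](C(C)C)(C(C)C)C(C)C)=CC1
F7 | step 2 | 4-(prop-1-en-2-yl)cyclohexan-1-one | C=C(C)C1CCC(=O)CC1
F8 | step 2 | (S)-trimethyl{[4-(prop-1-en-2-yl)cyclohex-1-en-1-yl]oxy}silane | C=C(C)[C@H]1CCC(O[Si](C)(C)C)=CC1
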